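All runs are simulated for an exercise; the scatter is artificial.

4 questions stand here, and 3 of them ask for one number in 3 flasks: how much of target plus side product A is target.

| flask | substrate | partner | remark | time |
|---|---|---|---|---|
| ash | 0.010 M | 0.025 M | run made earlier |  |
| maple | 0.010 M | 0.013 M | run made earlier |  |
| south-east | 0.010 M | 0.0250 M (fed, over 20 min) | all else is in the flask from the start; the feed brings no volume worth counting | 25 min |
| south-west | 0.010 M | 0.0250 M | everything together at the start | 25 min |
| north-east | 0.010 M (fed, over 20 min) | 0.0250 M | all else is in the flask from the start; the feed brings no volume worth counting | 25 min |

| run | time / min | target / % | side product A / % |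
|---|---|---|---|
| ash | 0.833 | 6 | 2 |
| ash | 2.50 | 9 | 7 |
| ash | 4.00 | 10 | 12 |
| ash | 6.00 | 4 | 15 |
| ash | 10.0 | 9 | 16 |
| ash | 12.0 | 6 | 13 |
| ash | 15.0 | 7 | 14 |
| maple | 1.00 | 5 | 3 |
| maple | 2.00 | 8 | 4 |
| maple | 3.00 | 8 | 8 |
| maple | 4.00 | 9 | 14 |
| maple | 5.00 | 9 | 12 |
| maple | 6.00 | 10 | 14 |
| maple | 8.00 | 12 | 14 |

(each reading ± 1.5 percentage points)

- the flask that comes out highest in share of target in target plus side product A, or "all alike" when all lie within 1.5 percentage points (south-east / south-west / north-east / all alike)
- share of target in target plus side product A at the end, south-east
- share of target in target plus side product A at the end, south-west
- share of target in target plus side product A at the end, north-east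

- in percentages every species weighs as the substrate in it: one side product B counts as two
- the analysis behind the earlier runs scatters by 1.5 percentage points, standard deviation
- what may be going on: substrate <-> intermediate; partner + intermediate -> side product A; partner + intermediate -> target; substrate + target -> side product B

I first ask what level target must reach. On the card, substrate feeds target through the intermediate and also destroys it, so both rates carry [substrate], and they balance at a [target] in which [substrate] cancels. The readings of ash and maple, pooled from 4.00 min on, put that level at 8.44 × 10⁻⁴ M, which is 8.44% of the charge. This is the ceiling of target, the [target] at which making and loss are equal, a quasi-steady state. Side product A reads 13.8% over the same readings, so a flask held at the ceiling gives a share of 38.0%.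

Now the settings. Feeding substrate lowers [substrate], but the ceiling contains none, so I put north-east beside south-west, both near that share.

Feeding partner is another matter. The first step takes no partner, and in ash side product A reads 7% at 2.50 min, half its late level, a time shorter than the feed. So in south-east substrate can leave while partner still arrives, and target made once substrate has gone can pass the ceiling. I expect south-east highest, though I cannot say by how much.

The forecast differs over south-east: it says all alike, with south-east 35% (27% to 42%), south-west 37% (31% to 43%) and north-east 38% (31% to 46%), on the ground that the partner feed “roughly matches demand, so it costs little”.

The simulation gives south-east as highest, at 54.2%, with south-west at 35.5% and north-east at 34.9%. In south-east, target stands at 19.8% at 12.5 min, with substrate down to 0.297%. Against the ceiling of 8.44%, south-west ends at 8.30% and north-east at 7.89%, while south-east ends at 2.33 times the ceiling.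

    substrate ⇌ intermediate (K = 39.5, k = 0.213 /min)
    partner + intermediate → side product A (k = 49.5 /M/min)
    partner + intermediate → target (k = 153 /M/min)
    substrate + target → side product B (k = 212 /M/min)

The neighbour is north-east with 0.025 M of substrate. The same ceiling is 3.38% of that charge, which with 13.8% of side product A gives a share of 19.7%. The simulation gives 3.40% of target and a share of 19.5%.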